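**Plan**

- Retrosynthetic cuts, in order: the two ester C–O bonds at O3 and O9 (made as hex-2-ynoates, Z geometry from syn semihydrogenation); C7–C11 (acetone aldol); C5–C6 of ring B (radical closure); C8–C7 (vinyl Grignard on a Weinreb amide); C9–O (enolate hydroxylation); C5=C14 (methylenation); C10–C9 (enolate alkylation).
- Enabling feature: quaternary C5 carries both the C14 methyl and the ring-B methylene C6. A C5=C14 exocyclic alkene on ring A can therefore accept a hydrogen atom at C14, and the tertiary C5 radical can close ring B onto C6 of a vinyl ketone tethered through C10 (C10–C9–C8(=O)–C7=C6).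
- Forward order: ring A first (from 2-methylcyclohex-2-en-1-one), then the C9–C6 chain on C10, then ring B by the radical step (18 → 19), then C11–C13, the 8-hydroxyl and the esters.
- Stereochemistry: C3 from a CBS reduction; C4 and C10 by equilibration of a 2,6-disubstituted cyclohexanone to its all-equatorial isomer under control of C3; C9 by A(1,3)-controlled enolate hydroxylation; C5 in the ring closure (trans fusion); C7 by aldol anti to the C14 methyl; C8 by equatorial hydride delivery.

Key step: step 11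

Remark: eremophilane numbering is used (ring A = C1–C5, C10; ring B = C5–C10; C14 on C5, C15 on C4, C11–C13 on C7); β is the face of the C14 and C15 methyls, α the opposite face; TBS = tert-butyldimethylsilyl, TES = triethylsilyl.

**Route**

Step 1
Reactants: 1 2-methylcyclohex-2-en-1-one
Product: 2 (1R)-2-methylcyclohex-2-en-1-ol
Conditions: (S)-1-methyl-3,3-diphenyltetrahydro-1H,3H-pyrrolo[1,2-c][1,3,2]oxazaborole (10 mol%), BH3·SMe2, THF, −20 °C; MeOH quench
Reagents that add atoms: none
Why: Corey–Bakshi–Shibata reduction, in which the oxazaborolidine–borane complex binds the ketone with the α-methylalkenyl arm as the larger substituent and delivers hydride 1,2 to one face, should give the (R)-allylic alcohol whose carbinol carbon becomes C3.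

Step 2
Reactants: 2 (1R)-2-methylcyclohex-2-en-1-ol
Product: 3 tert-butyldimethyl{[(1R)-2-methylcyclohex-2-en-1-yl]oxy}silane
Conditions: TBSCl, imidazole, DMF, rt
Reagents that add atoms: tert-butyldimethylsilyl chloride, CC(C)(C)[Si](C)(C)Cl
Why: Imidazole-promoted silylation of a secondary alcohol gives a silyl ether that is stable to the bases, organometallics and radical conditions ahead and has no easily abstracted hydrogen next to oxygen.

Step 3
Reactants: 3 tert-butyldimethyl{[(1R)-2-methylcyclohex-2-en-1-yl]oxy}silane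
Product: 5 (1R,2S,3R)-3-[(tert-butyldimethylsilyl)oxy]-2-methylcyclohexan-1-ol, via alkylborane 4 (not isolated)
Conditions: BH3·THF, THF, 0 °C to rt; then aq. NaOH, H2O2, 0 °C
Reagents that add atoms: hydrogen peroxide, OO
Why: Hydroboration–oxidation places boron on the less substituted, oxygen-remote alkene carbon, syn to the new C–H and anti to the silyloxy group, and oxidation with retention gives the alcohol; the configuration created at the methyl-bearing carbon does not matter because it is reset in step 5.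

Step 4
Reactants: 5 (1R,2S,3R)-3-[(tert-butyldimethylsilyl)oxy]-2-methylcyclohexan-1-ol
Product: 6 (2R,3R)-3-[(tert-butyldimethylsilyl)oxy]-2-methylcyclohexan-1-one
Conditions: Dess–Martin periodinane, NaHCO3, CH2Cl2, 0 °C to rt
Reagents that add atoms: none
Why: Dess–Martin oxidation converts the secondary alcohol into the ketone under buffered, non-basic conditions that leave the β-silyloxy ketone intact.

Step 5
Reactants: 6 (2R,3R)-3-[(tert-butyldimethylsilyl)oxy]-2-methylcyclohexan-1-one; 7 ethyl iodoacetate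
Product: 10 ethyl 2-[(1S,3S,4R)-4-[(tert-butyldimethylsilyl)oxy]-3-methyl-2-oxocyclohexyl]acetate, via lithium enolate 8 (not isolated), via kinetic epimer 9 (not isolated)
Conditions: LiN(iPr)2, THF, −78 °C; 7, DMPU, −78 to −20 °C; then NaOEt (0.3 equiv), EtOH, 0 °C to rt; aq. NH4Cl
Reagents that add atoms: ethyl iodoacetate (7), ICC(=O)OCC
Why: Kinetic deprotonation at the CH2 flank and SN2 alkylation of the enolate form C10–C9, and brief alkoxide equilibration of both α-centres (C4 and C10) should funnel all epimers into the isomer with silyloxy, methyl and acetate arm equatorial, so that C3 sets C4 and C10.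

Step 6
Reactants: 10 ethyl 2-[(1S,3S,4R)-4-[(tert-butyldimethylsilyl)oxy]-3-methyl-2-oxocyclohexyl]acetate; 11 dibromomethane
Product: 12 ethyl 2-[(1S,3R,4R)-4-[(tert-butyldimethylsilyl)oxy]-3-methyl-2-methylidenecyclohexyl]acetate
Conditions: Zn, CH2Br2, TiCl4, THF, 0 °C (reagent aged); then 10, CH2Cl2, 0 °C to rt
Reagents that add atoms: dibromomethane (11), BrCBr
Why: Takai–Lombardo methylenation with the non-basic zinc/titanium methylene reagent should olefinate the hindered, enolisable ketone without touching the ester, the silyl ether or the two α-stereocentres, giving the C5=C14 alkene.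

Step 7
Reactants: 12 ethyl 2-[(1S,3R,4R)-4-[(tert-butyldimethylsilyl)oxy]-3-methyl-2-methylidenecyclohexyl]acetate
Product: 14 ethyl (2S)-2-hydroxy-2-[(1R,3R,4R)-4-[(tert-butyldimethylsilyl)oxy]-3-methyl-2-methylidenecyclohexyl]acetate, via potassium enolate 13 (not isolated)
Conditions: KN(SiMe3)2, THF, −78 °C; 3-phenyl-2-(phenylsulfonyl)oxaziridine, −78 °C; aq. NH4Cl
Reagents that add atoms: 3-phenyl-2-(phenylsulfonyl)oxaziridine, O=S(=O)(c1ccccc1)N1OC1c1ccccc1
Why: Davis oxidation of the ester enolate, in which H10 eclipses the enolate plane to avoid A(1,3) strain and the oxaziridine approaches C9 from the side of C1, away from C5 and its exocyclic methylene, should give the 9S alcohol.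

Step 8
Reactants: 14 ethyl (2S)-2-hydroxy-2-[(1R,3R,4R)-4-[(tert-butyldimethylsilyl)oxy]-3-methyl-2-methylidenecyclohexyl]acetate
Product: 15 ethyl (2S)-2-[(tert-butyldimethylsilyl)oxy]-2-[(1R,3R,4R)-4-[(tert-butyldimethylsilyl)oxy]-3-methyl-2-methylidenecyclohexyl]acetate
Conditions: TBSOTf, 2,6-lutidine, CH2Cl2, −78 to 0 °C
Reagents that add atoms: tert-butyldimethylsilyl trifluoromethanesulfonate, CC(C)(C)[Si](C)(C)OS(=O)(=O)C(F)(F)F
Why: Silyl triflate silylation protects the hindered α-hydroxy ester without epimerisation, and the bulky 9-silyloxy group later steers the ring closure.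

Step 9
Reactants: 15 ethyl (2S)-2-[(tert-butyldimethylsilyl)oxy]-2-[(1R,3R,4R)-4-[(tert-butyldimethylsilyl)oxy]-3-methyl-2-methylidenecyclohexyl]acetate
Product: 16 (2S)-2-[(tert-butyldimethylsilyl)oxy]-2-[(1R,3R,4R)-4-[(tert-butyldimethylsilyl)oxy]-3-methyl-2-methylidenecyclohexyl]-N-methoxy-N-methylacetamide
Conditions: MeNHOMe·HCl, iPrMgCl, THF, −20 to 0 °C
Reagents that add atoms: N,O-dimethylhydroxylamine hydrochloride, CNOC.Cl
Why: Weinreb amide formation by aminolysis of the ester with the chloromagnesium amide of N,O-dimethylhydroxylamine proceeds below 0 °C and should not disturb the α-silyloxy centre.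

Step 10
Reactants: 16 (2S)-2-[(tert-butyldimethylsilyl)oxy]-2-[(1R,3R,4R)-4-[(tert-butyldimethylsilyl)oxy]-3-methyl-2-methylidenecyclohexyl]-N-methoxy-N-methylacetamide; 17 vinylmagnesium bromide
Product: 18 (1S)-1-[(tert-butyldimethylsilyl)oxy]-1-[(1R,3R,4R)-4-[(tert-butyldimethylsilyl)oxy]-3-methyl-2-methylidenecyclohexyl]but-3-en-2-one
Conditions: 17, THF, −78 to 0 °C; inverse quench into cold aq. KHSO4
Reagents that add atoms: vinylmagnesium bromide (17), C=C[Mg]Br
Why: Weinreb ketone synthesis delivers a single vinyl group because the chelated adduct holds until the acidic quench, which also protonates the released amine before it can add to the new enone.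

Step 11
Reactants: 18 (1S)-1-[(tert-butyldimethylsilyl)oxy]-1-[(1R,3R,4R)-4-[(tert-butyldimethylsilyl)oxy]-3-methyl-2-methylidenecyclohexyl]but-3-en-2-one
Product: 19 3α,9α-bis[(tert-butyldimethylsilyl)oxy]-4β,5β-dimethyl-10αH-decalin-8-one (trans-fused)
Conditions: Fe(acac)3 (0.3 equiv), PhSiH3 (2.5 equiv), EtOH/ethylene glycol 5:1, 0.02 M, degassed, 60 °C
Reagents that add atoms: none
Why: An iron hydride formed from Fe(acac)3 and PhSiH3 transfers a hydrogen atom to C14 of the electron-rich 1,1-disubstituted alkene, which makes C14 the methyl group and leaves a nucleophilic tertiary radical at C5; this adds to C6, the β-carbon of the vinyl ketone, and the α-keto radical at C7 is reduced to the enolate and protonated by ethanol. The closest known reaction type is the iron-mediated hydrogen-atom-transfer reductive coupling of unactivated alkenes with enones (a radical Giese addition), used here intramolecularly. Ring B closes 6-endo-trig because the carbonyl C8 lies inside the tether, whereas the 5-exo alternative would require attack at the α-carbon C7 and would give an unstabilised primary radical. The new stereocentre C5 is set by a chair-like transition state in which the C10–C9 bond stays equatorial on ring A, C6 bonds to C5 equatorially and C14 becomes axial, which is the trans fusion. The step needs hydrogen-atom transfer to the exocyclic alkene and not to the enone, which the polarity of the metal hydride favours, and trans over cis fusion, which the 9α-silyloxy group secures because it is equatorial in the trans chair but would be 1,3-diaxial to C14 in the cis-fused one.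

Step 12
Reactants: 19 3α,9α-bis[(tert-butyldimethylsilyl)oxy]-4β,5β-dimethyl-10αH-decalin-8-one; 20 acetone
Product: 22 7α-(2-hydroxypropan-2-yl)-3α,9α-bis[(tert-butyldimethylsilyl)oxy]-4β,5β-dimethyl-10αH-decalin-8-one, via lithium enolate 21 (not isolated)
Conditions: LiN(iPr)2, THF, −78 °C; 20, −78 °C; AcOH quench at −78 °C
Reagents that add atoms: acetone (20), CC(C)=O
Why: Kinetic enolisation at the C7 methylene (C9–H is tertiary, oxygen-bearing and shielded by the axial C14 methyl) followed by aldol addition to acetone on the α face, anti to the 1,3-related C14 methyl, should place the hydroxyisopropyl group equatorial at C7.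

Step 13
Reactants: 22 7α-(2-hydroxypropan-2-yl)-3α,9α-bis[(tert-butyldimethylsilyl)oxy]-4β,5β-dimethyl-10αH-decalin-8-one
Product: 23 7α-(2-hydroxypropan-2-yl)-3α,9α-bis[(tert-butyldimethylsilyl)oxy]-4β,5β-dimethyl-10αH-decalin-8α-ol
Conditions: LiBH(s-Bu)3, THF, −78 °C; AcOH quench at −78 °C
Reagents that add atoms: none
Why: Reduction with a bulky trialkylborohydride delivers hydride along the equatorial direction of the ring-B chair and should give the axial 8α-alcohol, with the cold acidic quench preventing silyl migration from O9.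

Step 14
Reactants: 23 7α-(2-hydroxypropan-2-yl)-3α,9α-bis[(tert-butyldimethylsilyl)oxy]-4β,5β-dimethyl-10αH-decalin-8α-ol
Product: 24 8α-O-triethylsilyl ether of 23
Conditions: Et3SiCl, imidazole, DMAP (cat.), DMF, 40 °C
Reagents that add atoms: chlorotriethylsilane, CC[Si](Cl)(CC)CC
Why: Chlorosilane/imidazole silylation reacts with the secondary 8-hydroxyl but not with the tertiary alcohol, which is thereby left as the only site for elimination.

Step 15
Reactants: 24 8α-O-triethylsilyl ether of 23
Product: 25 3α,9α-bis[(tert-butyldimethylsilyl)oxy]-8α-[(triethylsilyl)oxy]-10αH-eremophil-11-ene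
Conditions: Burgess reagent (methyl N-(triethylammoniosulfonyl)carbamate), toluene, 60 °C
Reagents that add atoms: none
Why: Burgess dehydration of the tertiary alcohol by syn elimination should run toward a methyl group, because H7 is a single axial hydrogen under the C14 methyl and the alternative tetrasubstituted C7=C11 alkene would clash with the 8-silyloxy group, so C7 keeps its configuration.

Step 16
Reactants: 25 3α,9α-bis[(tert-butyldimethylsilyl)oxy]-8α-[(triethylsilyl)oxy]-10αH-eremophil-11-ene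
Product: 26 10αH-eremophil-11-ene-3α,8α,9α-triol
Conditions: Bu4NF, THF, rt to 50 °C
Reagents that add atoms: none
Why: Fluoride-mediated desilylation removes the triethylsilyl and both tert-butyldimethylsilyl ethers in one operation, and nothing in the triol is base-labile.

Step 17
Reactants: 26 10αH-eremophil-11-ene-3α,8α,9α-triol; 27 hex-2-ynoic acid
Product: 28 8α-hydroxy-10αH-eremophil-11-ene-3α,9α-diyl bis(hex-2-ynoate)
Conditions: 27 (2.2 equiv), N,N'-diisopropylcarbodiimide, DMAP (cat.), CH2Cl2, −20 to 0 °C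
Reagents that add atoms: hex-2-ynoic acid (27), CCCC#CC(=O)O
Why: Steglich esterification under stoichiometric control should acylate the equatorial 3- and 9-hydroxyls ahead of the axial 8-hydroxyl, which is flanked by two equatorial substituents, and an 8-O-acyl isomer would be less stable than the equatorial 9-ester.

Step 18
Reactants: 28 8α-hydroxy-10αH-eremophil-11-ene-3α,9α-diyl bis(hex-2-ynoate)
Product: 29 8α-hydroxy-10αH-eremophil-11-ene-3α,9α-diyl bis[(2Z)-hex-2-enoate] (CNP0420276.1)
Conditions: H2 (1 atm), Pd on CaCO3 poisoned with Pb(OAc)2, quinoline, EtOAc, rt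
Reagents that add atoms: none
Why: Lindlar semihydrogenation adds one equivalent of H2 syn to each conjugated alkyne to give both (Z)-hex-2-enoates, while the poisoned catalyst should leave the 1,1-disubstituted isopropenyl alkene and the enoates alone.

**Compound list**

1 | 2-methylcyclohex-2-en-1-one | CC1=CCCCC1=O | starting material
2 | (1R)-2-methylcyclohex-2-en-1-ol | O[C@H]1C(C)=CCCC1 | intermediate
3 | tert-butyldimethyl{[(1R)-2-methylcyclohex-2-en-1-yl]oxy}silane | CC(C)(C)[Si](C)(C)O[C@H]1C(C)=CCCC1 | intermediate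
4 | [(1R,2S,3R)-3-(TBS-oxy)-2-methylcyclohexyl]borane (boron trans to methyl and to the silyloxy group) | B[C@H]1[C@H](C)[C@H](O[Si](C)(C)C(C)(C)C)CCC1 | intermediate (not isolated)
5 | (1R,2S,3R)-3-[(tert-butyldimethylsilyl)oxy]-2-methylcyclohexan-1-ol | O[C@H]1[C@H](C)[C@H](O[Si](C)(C)C(C)(C)C)CCC1 | intermediate
6 | (2R,3R)-3-[(tert-butyldimethylsilyl)oxy]-2-methylcyclohexan-1-one | O=C1[C@H](C)[C@H](O[Si](C)(C)C(C)(C)C)CCC1 | intermediate
7 | ethyl iodoacetate | ICC(=O)OCC | starting material
8 | lithium (5R,6R)-5-(TBS-oxy)-6-methylcyclohex-1-en-1-olate | [Li]OC1=CCC[C@@H](O[Si](C)(C)C(C)(C)C)[C@H]1C | intermediate (not isolated)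
9 | ethyl 2-[(1S,3R,4R)-4-(TBS-oxy)-3-methyl-2-oxocyclohexyl]acetate (kinetic epimer, methyl cis to silyloxy) | O=C1[C@H](C)[C@H](O[Si](C)(C)C(C)(C)C)CC[C@H]1CC(=O)OCC | intermediate (not isolated)
10 | ethyl 2-[(1S,3S,4R)-4-(TBS-oxy)-3-methyl-2-oxocyclohexyl]acetate (all-equatorial) | O=C1[C@@H](C)[C@H](O[Si](C)(C)C(C)(C)C)CC[C@H]1CC(=O)OCC | intermediate
11 | dibromomethane | BrCBr | starting material
12 | ethyl 2-[(1S,3R,4R)-4-(TBS-oxy)-3-methyl-2-methylidenecyclohexyl]acetate | C=C1[C@@H](C)[C@H](O[Si](C)(C)C(C)(C)C)CC[C@H]1CC(=O)OCC | intermediate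
13 | potassium enolate of 12 | C=C1[C@@H](C)[C@H](O[Si](C)(C)C(C)(C)C)CC[C@H]1C=C(O[K])OCC | intermediate (not isolated)
14 | ethyl (2S)-2-hydroxy-2-[(1R,3R,4R)-4-(TBS-oxy)-3-methyl-2-methylidenecyclohexyl]acetate | C=C1[C@@H](C)[C@H](O[Si](C)(C)C(C)(C)C)CC[C@H]1[C@H](O)C(=O)OCC | intermediate
15 | ethyl (2S)-2-(TBS-oxy)-2-[(1R,3R,4R)-4-(TBS-oxy)-3-methyl-2-methylidenecyclohexyl]acetate | C=C1[C@@H](C)[C@H](O[Si](C)(C)C(C)(C)C)CC[C@H]1[C@H](O[Si](C)(C)C(C)(C)C)C(=O)OCC | intermediate
16 | (2S)-2-(TBS-oxy)-2-[(1R,3R,4R)-4-(TBS-oxy)-3-methyl-2-methylidenecyclohexyl]-N-methoxy-N-methylacetamide | C=C1[C@@H](C)[C@H](O[Si](C)(C)C(C)(C)C)CC[C@H]1[C@H](O[Si](C)(C)C(C)(C)C)C(=O)N(C)OC | intermediate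
17 | vinylmagnesium bromide | C=C[Mg]Br | starting material
18 | (1S)-1-(TBS-oxy)-1-[(1R,3R,4R)-4-(TBS-oxy)-3-methyl-2-methylidenecyclohexyl]but-3-en-2-one | C=C1[C@@H](C)[C@H](O[Si](C)(C)C(C)(C)C)CC[C@H]1[C@H](O[Si](C)(C)C(C)(C)C)C(=O)C=C | intermediate
19 | 3α,9α-bis(TBS-oxy)-4β,5β-dimethyl-10αH-decalin-8-one (trans-fused) | O=C1CC[C@]2(C)[C@@H](C)[C@H](O[Si](C)(C)C(C)(C)C)CC[C@H]2[C@@H]1O[Si](C)(C)C(C)(C)C | intermediate
20 | acetone | CC(C)=O | starting material
21 | lithium enolate of 19 (C7=C8) | [Li]OC1=CC[C@]2(C)[C@@H](C)[C@H](O[Si](C)(C)C(C)(C)C)CC[C@H]2[C@@H]1O[Si](C)(C)C(C)(C)C | intermediate (not isolated)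
22 | 7α-(2-hydroxypropan-2-yl)-3α,9α-bis(TBS-oxy)-4β,5β-dimethyl-10αH-decalin-8-one | CC(C)(O)[C@@H]1C[C@]2(C)[C@@H](C)[C@H](O[Si](C)(C)C(C)(C)C)CC[C@H]2[C@H](O[Si](C)(C)C(C)(C)C)C1=O | intermediate
23 | 7α-(2-hydroxypropan-2-yl)-3α,9α-bis(TBS-oxy)-4β,5β-dimethyl-10αH-decalin-8α-ol | CC(C)(O)[C@@H]1C[C@]2(C)[C@@H](C)[C@H](O[Si](C)(C)C(C)(C)C)CC[C@H]2[C@H](O[Si](C)(C)C(C)(C)C)[C@@H]1O | intermediate
24 | 8α-O-triethylsilyl ether of 23 | CC(C)(O)[C@@H]1C[C@]2(C)[C@@H](C)[C@H](O[Si](C)(C)C(C)(C)C)CC[C@H]2[C@H](O[Si](C)(C)C(C)(C)C)[C@@H]1O[Si](CC)(CC)CC | intermediate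
25 | 3α,9α-bis(TBS-oxy)-8α-(TES-oxy)-10αH-eremophil-11-ene | C=C(C)[C@@H]1C[C@]2(C)[C@@H](C)[C@H](O[Si](C)(C)C(C)(C)C)CC[C@H]2[C@H](O[Si](C)(C)C(C)(C)C)[C@@H]1O[Si](CC)(CC)CC | intermediate
26 | 10αH-eremophil-11-ene-3α,8α,9α-triol | C=C(C)[C@@H]1C[C@]2(C)[C@@H](C)[C@H](O)CC[C@H]2[C@H](O)[C@@H]1O | intermediate
27 | hex-2-ynoic acid | CCCC#CC(=O)O | starting material
28 | 8α-hydroxy-10αH-eremophil-11-ene-3α,9α-diyl bis(hex-2-ynoate) | C=C(C)[C@@H]1C[C@]2(C)[C@@H](C)[C@H](OC(=O)C#CCCC)CC[C@H]2[C@H](OC(=O)C#CCCC)[C@@H]1O | intermediate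
29 | (3R,4R,5R,7S,8R,9S,10R)-8-hydroxyeremophil-11-ene-3,9-diyl bis[(2Z)-hex-2-enoate] (CNP0420276.1) | C=C(C)[C@@H]1C[C@]2(C)[C@@H](C)[C@H](OC(=O)/C=C\CCC)CC[C@H]2[C@H](OC(=O)/C=C\CCC)[C@@H]1O | target

**Count**

Total steps: 18. Longest linear sequence: 18 steps (1 → 29); compounds 7, 11, 17, 20 and 27 are commercial.

**Steps most likely to fail**

The ring closure (step 11) is ranked below the three steps here because it rests on a well-precedented reaction type and on the substrate biases named in its entry.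

Step 7. What may go wrong: weak facial discrimination in the oxidation of the acyclic ester enolate, which is steered only by A(1,3) strain, and competing addition of the enolate to the sulfonimine by-product.
Fallback, setting out from 10 and rejoining at 16: a cyclic template replaces acyclic control. LiBH(s-Bu)3 reduces the ketone of 10 from the equatorial direction, and the axial 5β-alkoxide closes onto the cis-disposed ester to give the cis-fused γ-lactone F1. Its enolate (LiN(iPr)2, THF, −78 °C) is oxidised by the same oxaziridine on the convex face, trans to C1, which corresponds to the 9S configuration, giving the hydroxy lactone F2. Silylation (TBSOTf, 2,6-lutidine) gives the silyloxy lactone F3. Opening with MeNHOMe·HCl/AlMe3 gives the 5β-hydroxy Weinreb amide F4, Dess–Martin oxidation gives the keto Weinreb amide F5, and Takai–Lombardo methylenation (Zn, CH2Br2, TiCl4) returns to 16.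

Step 15. What may go wrong: loss of regiocontrol in the elimination (proton removed from C7 instead of a methyl group, giving the tetrasubstituted 7(11)-alkene), or ionisation of the tertiary sulfamate with skeletal side reactions.

Step 17. What may go wrong: over-acylation at O8, or acyl migration between the cis-related O8 and O9 under the basic catalyst.
Fallback, setting out from 23 and rejoining at 28: an orthogonal ether on O8 replaces kinetic site selection. The secondary hydroxyl of 23 is converted with 4-methoxybenzyl 2,2,2-trichloroacetimidate and La(OTf)3 (cat.) into the 8-O-(4-methoxybenzyl) ether F6. Burgess dehydration gives the isopropenyl compound F7, Bu4NF gives the 3,9-diol F8, and exhaustive esterification with 27 (N,N'-diisopropylcarbodiimide, DMAP) gives the bis(hex-2-ynoate) F9. DDQ in CH2Cl2/pH 7 buffer removes the benzyl ether and returns to 28.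

**Further compounds**

F1 | step 7 | cis-fused lactone: 6-(TBS-oxy)-7-methylhexahydro-1-benzofuran-2(3H)-one (O on C5 β, 3α-silyloxy, 4β-methyl) | O=C1C[C@@H]2CC[C@@H](O[Si](C)(C)C(C)(C)C)[C@H](C)[C@@H]2O1
F2 | step 7 | (9S)-hydroxy lactone: 3-hydroxy derivative of F1, hydroxyl trans to C1 | O=C1[C@@H](O)[C@@H]2CC[C@@H](O[Si](C)(C)C(C)(C)C)[C@H](C)[C@@H]2O1
F3 | step 7 | silyloxy lactone: 3-(TBS-oxy) derivative of F1 | O=C1[C@@H](O[Si](C)(C)C(C)(C)C)[C@@H]2CC[C@@H](O[Si](C)(C)C(C)(C)C)[C@H](C)[C@@H]2O1
F4 | step 7 | 5β-hydroxy Weinreb amide: (2S)-2-(TBS-oxy)-2-[4-(TBS-oxy)-2-hydroxy-3-methylcyclohexyl]-N-methoxy-N-methylacetamide | CON(C)C(=O)[C@@H](O[Si](C)(C)C(C)(C)C)[C@@H]1CC[C@@H](O[Si](C)(C)C(C)(C)C)[C@H](C)[C@@H]1O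
F5 | step 7 | keto Weinreb amide: (2S)-2-(TBS-oxy)-2-[4-(TBS-oxy)-3-methyl-2-oxocyclohexyl]-N-methoxy-N-methylacetamide | CON(C)C(=O)[C@@H](O[Si](C)(C)C(C)(C)C)[C@@H]1CC[C@@H](O[Si](C)(C)C(C)(C)C)[C@H](C)C1=O
F6 | step 17 | 8-O-(4-methoxybenzyl) ether of 23 | CC(C)(O)[C@@H]1C[C@]2(C)[C@@H](C)[C@H](O[Si](C)(C)C(C)(C)C)CC[C@H]2[C@H](O[Si](C)(C)C(C)(C)C)[C@@H]1OCc1ccc(OC)cc1
F7 | step 17 | 3α,9α-bis(TBS-oxy)-8α-(4-methoxybenzyloxy)-10αH-eremophil-11-ene | C=C(C)[C@@H]1C[C@]2(C)[C@@H](C)[C@H](O[Si](C)(C)C(C)(C)C)CC[C@H]2[C@H](O[Si](C)(C)C(C)(C)C)[C@@H]1OCc1ccc(OC)cc1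
F8 | step 17 | 8α-(4-methoxybenzyloxy)-10αH-eremophil-11-ene-3α,9α-diol | C=C(C)[C@@H]1C[C@]2(C)[C@@H](C)[C@H](O)CC[C@H]2[C@H](O)[C@@H]1OCc1ccc(OC)cc1
F9 | step 17 | 8α-(4-methoxybenzyloxy)-10αH-eremophil-11-ene-3α,9α-diyl bis(hex-2-ynoate) | C=C(C)[C@@H]1C[C@]2(C)[C@@H](C)[C@H](OC(=O)C#CCCC)CC[C@H]2[C@H](OC(=O)C#CCCC)[C@@H]1OCc1ccc(OC)cc1
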